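Retrosynthesis (azulene numbering C1–C8a; ring A = cyclopentene, ring B = cycloheptane): first the two O–Si bonds are removed. Then C3a–H and the C2=C3 alkene go back, by anti SE2′ protodesilylation, to a 2-trimethylsilyl Δ3(3a)-alkene. Then C2–C3 and C3a–C8a are cut together, which opens rings A and B at once. Last come the C7–C8 acyl bond, the C4–alkyne bond, C5–C6 and the side-chain C–C bond.
Enabling feature: the exocyclic methylene C8=CH2 of ring B sits on the atom next to ring-fusion carbon C8a. C8(=CH2)–C8a is therefore a disguised vinylcyclopropane: C8a–C1–C2 of ring A is the opened cyclopropane, C3/C3a is an internal alkyne, and C4–C7 is the tether that becomes ring B.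
Forward order: crotylboration, γ-lactone (temporary ring), alkylation and lactone opening with propynyllithium build the chain. The silylcyclopropane fragment is joined by acyl Negishi coupling. Both rings then arise together in one rhodium-catalysed (3+2) cycloaddition, and protodesilylation and desilylation finish the route.
Stereochemistry: the side-chain C–O/C–CH3 pair comes from Brown crotylboration, and C5 from alkylation anti to the lactone substituents. C4 and C7 come from catalyst-controlled ketone reductions. C8a and C2 come from a Charette cyclopropane (retention), and C3a from anti SE2′ attack relayed by the C2–Si bond.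

Key step: step 18

Remark: the SMILES defines a trans-fused hydroazulene (H-3a and H-8a anti), and the route is built for this configuration; ethyl 4-methylpent-4-enoate and (E)-3-(trimethylsilyl)prop-2-en-1-ol are taken as commercial.

Step 1
Reactants: 1 ethyl 4-methylpent-4-enoate
Product: 2 4-methylpent-4-enal
Conditions: i-Bu2AlH (1.05 equiv), CH2Cl2, −78 °C; aq. potassium sodium tartrate
Reagents that add atoms: none
Why: Partial ester reduction at low temperature stops at the tetrahedral aluminium hemiacetal, which releases the aldehyde only on work-up.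

Step 2
Reactants: 2 4-methylpent-4-enal
Product: 4 (3S,4S)-3,7-dimethylocta-1,7-dien-4-ol, via borinate ester 3 (not isolated)
Conditions: (Z)-crotylbis(isopinocampheyl)borane (freshly prepared reagent solution, enantiomer giving 3S,4S), THF/Et2O, −78 °C; then NaOH, H2O2, 0 °C to rt
Reagents that add atoms: (Z)-crotylbis(isopinocampheyl)borane, C/C=C\CB(C1CC2CC(C1C)C2(C)C)C1CC2CC(C1C)C2(C)C
Why: Brown asymmetric crotylboration, in which the closed chair transition state turns the Z-crotyl geometry into the syn O/CH3 relation and the isopinocampheyl groups choose the aldehyde face, so both side-chain stereocentres are set.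

Step 3
Reactants: 4 (3S,4S)-3,7-dimethylocta-1,7-dien-4-ol
Product: 6 (3S,4S)-3,7-dimethyloct-7-ene-1,4-diol, via bis(disiamylboryl) adduct 5 (not isolated)
Conditions: disiamylborane (Sia2BH, 2.3 equiv, freshly prepared), THF, 0 °C; then NaOH, H2O2
Reagents that add atoms: hydrogen peroxide, OO
Why: Chemoselective anti-Markovnikov hydroboration–oxidation, in which the bulky dialkylborane prefers the monosubstituted vinyl group to the 1,1-disubstituted alkene and no stereocentre is touched.

Step 4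
Reactants: 6 (3S,4S)-3,7-dimethyloct-7-ene-1,4-diol
Product: 8 (4S,5S)-4-methyl-5-(3-methylbut-3-enyl)oxolan-2-one, via lactol 7 (not isolated)
Conditions: TEMPO (10 mol %), PhI(OAc)2 (2.5 equiv), CH2Cl2, rt
Reagents that add atoms: none
Why: TEMPO/PhI(OAc)2 oxidative lactonisation, in which the primary alcohol is oxidised first, the aldehyde closes to the lactol and this is oxidised on to the cis-4,5-disubstituted γ-lactone while the alkene stays inert.

Step 5
Reactants: 8 (4S,5S)-4-methyl-5-(3-methylbut-3-enyl)oxolan-2-one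
Product: 10 tert-butyl 2-[(3S,4S,5S)-4-methyl-5-(3-methylbut-3-enyl)-2-oxooxolan-3-yl]acetate, via lithium enolate 9 (not isolated)
Conditions: LiN(i-Pr)2, THF, −78 °C; BrCH2CO2t-Bu, DMPU, −78 to −40 °C
Reagents that add atoms: tert-butyl bromoacetate, CC(C)(C)OC(=O)CBr
Why: Lactone enolate alkylation, in which the electrophile approaches the face opposite the cis-disposed 4-methyl and 5-alkyl groups and so sets the future C5 trans to the methyl group.

Step 6
Reactants: 10 tert-butyl 2-[(3S,4S,5S)-4-methyl-5-(3-methylbut-3-enyl)-2-oxooxolan-3-yl]acetate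
Product: 11 tert-butyl (3S)-3-[(2S,3S)-3-hydroxy-6-methylhept-6-en-2-yl]-4-oxohept-5-ynoate
Conditions: LiC≡CCH3 (1.1 equiv), THF, −78 °C; aq. NH4Cl at −78 °C
Reagents that add atoms: 1-propynyllithium, [Li]C#CC
Why: Acetylide addition to a γ-lactone stops after one addition because the lithium lactolate persists at −78 °C, the hindered tert-butyl ester is spared, and ring opening frees the hydroxyl that will carry the acetate.

Step 7
Reactants: 11 tert-butyl (3S)-3-[(2S,3S)-3-hydroxy-6-methylhept-6-en-2-yl]-4-oxohept-5-ynoate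
Product: 12 tert-butyl (3S)-3-[(2S,3S)-3-acetoxy-6-methylhept-6-en-2-yl]-4-oxohept-5-ynoate
Conditions: Ac2O, pyridine, DMAP (cat.), CH2Cl2, 0 °C
Reagents that add atoms: acetic anhydride, CC(=O)OC(C)=O
Why: Standard acylation traps the open hydroxy ketone, since the secondary alcohol is acylated much faster than the tertiary hemiketal hydroxyl of the closed form.

Step 8
Reactants: 12 tert-butyl (3S)-3-[(2S,3S)-3-acetoxy-6-methylhept-6-en-2-yl]-4-oxohept-5-ynoate
Product: 13 tert-butyl (3S,4R)-3-[(2S,3S)-3-acetoxy-6-methylhept-6-en-2-yl]-4-hydroxyhept-5-ynoate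
Conditions: Ru[(R,R)-TsDPEN](p-cymene) (2 mol %), i-PrOH, rt
Reagents that add atoms: none
Why: Noyori asymmetric transfer hydrogenation of an alkynyl ketone, in which the (R,R)-diamine catalyst sets the (R)-propargylic carbinol (future C4) under base-free conditions that spare the neighbouring stereocentre, the acetate and the alkene.

Step 9
Reactants: 13 tert-butyl (3S,4R)-3-[(2S,3S)-3-acetoxy-6-methylhept-6-en-2-yl]-4-hydroxyhept-5-ynoate
Product: 14 tert-butyl (3S,4R)-3-[(2S,3S)-3-acetoxy-6-methylhept-6-en-2-yl]-4-(tert-butyldimethylsilyloxy)hept-5-ynoate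
Conditions: TBSOTf, 2,6-lutidine, CH2Cl2, 0 °C
Reagents that add atoms: tert-butyldimethylsilyl triflate, CC(C)(C)[Si](C)(C)OS(=O)(=O)C(F)(F)F
Why: Silyl triflate silylation is fast enough for the hindered propargylic alcohol and forestalls its lactonisation onto the tert-butyl ester.

Step 10
Reactants: 14 tert-butyl (3S,4R)-3-[(2S,3S)-3-acetoxy-6-methylhept-6-en-2-yl]-4-(tert-butyldimethylsilyloxy)hept-5-ynoate
Product: 16 (3S,4R)-3-[(2S,3S)-3-acetoxy-6-methylhept-6-en-2-yl]-4-(tert-butyldimethylsilyloxy)hept-5-ynoic acid, via trimethylsilyl ester 15 (not isolated)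
Conditions: TMSOTf, 2,6-lutidine, CH2Cl2, 0 °C to rt; then pH 5 buffer, THF
Reagents that add atoms: none
Why: Silyl triflate-mediated cleavage of a tert-butyl ester (loss of isobutene) under buffered non-protic conditions leaves the TBS ether, the acetate and the acid-sensitive isopropenyl group intact.

Step 11
Reactants: 17 (E)-3-(trimethylsilyl)prop-2-en-1-ol
Product: 18 [(1S,2R)-2-(trimethylsilyl)cyclopropyl]methanol
Conditions: Et2Zn, CH2I2, DME, CH2Cl2, −10 °C; (4S,5S)-2-butyl-N,N,N′,N′-tetramethyl-1,3,2-dioxaborolane-4,5-dicarboxamide (1.2 equiv), −10 °C to rt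
Reagents that add atoms: diiodomethane, ICI
Why: Charette asymmetric Simmons–Smith cyclopropanation, in which the zinc alkoxide bound to the chiral dioxaborolane directs stereospecific methylene transfer to one alkene face and the E geometry gives the trans cyclopropane (future C8a and C2).

Step 12
Reactants: 18 [(1S,2R)-2-(trimethylsilyl)cyclopropyl]methanol
Product: 19 (1S,2R)-2-(trimethylsilyl)cyclopropane-1-carbaldehyde
Conditions: TEMPO (10 mol %), PhI(OAc)2 (1.1 equiv), CH2Cl2, rt
Reagents that add atoms: none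
Why: TEMPO-catalysed oxidation of a primary alcohol stops at the aldehyde under near-neutral conditions that do not epimerise the trans cyclopropane.

Step 13
Reactants: 19 (1S,2R)-2-(trimethylsilyl)cyclopropane-1-carbaldehyde
Product: 20 [(1R,2S)-2-ethynylcyclopropyl]trimethylsilane
Conditions: dimethyl (1-diazo-2-oxopropyl)phosphonate, K2CO3, MeOH, 0 °C to rt
Reagents that add atoms: dimethyl (1-diazo-2-oxopropyl)phosphonate, CC(=O)C(=[N+]=[N-])P(=O)(OC)OC
Why: Ohira–Bestmann (Seyferth–Gilbert) homologation converts the aldehyde into the terminal alkyne in one mild step without touching the ring stereocentres.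

Step 14
Reactants: 20 [(1R,2S)-2-ethynylcyclopropyl]trimethylsilane
Product: 22 [(1R,2R)-2-(1-bromovinyl)cyclopropyl]trimethylsilane, via internal vinylalane 21 (not isolated)
Conditions: Ni(dppp)Cl2 (3 mol %), i-Bu2AlH (1.3 equiv), THF, rt; then NBS, 0 °C
Reagents that add atoms: N-bromosuccinimide, O=C1CCC(=O)N1Br
Why: Nickel-catalysed α-selective hydroalumination places aluminium on the internal alkyne carbon and bromodealumination gives the 2-bromo-1-alkene without any cationic intermediate next to the cyclopropane.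

Step 15
Reactants: 16 (3S,4R)-3-[(2S,3S)-3-acetoxy-6-methylhept-6-en-2-yl]-4-(tert-butyldimethylsilyloxy)hept-5-ynoic acid; 22 [(1R,2R)-2-(1-bromovinyl)cyclopropyl]trimethylsilane
Product: 26 (5S,6R)-5-[(2S,3S)-3-acetoxy-6-methylhept-6-en-2-yl]-6-(tert-butyldimethylsilyloxy)-2-[(1S,2R)-2-(trimethylsilyl)cyclopropyl]non-1-en-7-yn-3-one, via acid chloride 23 (not isolated), via vinyllithium 24 (not isolated), via vinylzinc chloride 25 (not isolated)
Conditions: 16, 1-chloro-N,N,2-trimethylprop-1-en-1-amine, CH2Cl2, 0 °C; separately 22, t-BuLi (2 equiv), Et2O, −78 °C, then ZnCl2, THF; combine, Pd(PPh3)4 (5 mol %), THF, 0 °C to rt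
Reagents that add atoms: none
Why: Negishi acylation, in which the neutral Ghosez reagent makes the acid chloride without HCl and the alkenylzinc couples under zerovalent palladium catalysis while tolerating the acetate, silyl ether and alkyne.

Step 16
Reactants: 26 (5S,6R)-5-[(2S,3S)-3-acetoxy-6-methylhept-6-en-2-yl]-6-(tert-butyldimethylsilyloxy)-2-[(1S,2R)-2-(trimethylsilyl)cyclopropyl]non-1-en-7-yn-3-one
Product: 27 (3R,5S,6R)-5-[(2S,3S)-3-acetoxy-6-methylhept-6-en-2-yl]-6-(tert-butyldimethylsilyloxy)-2-[(1S,2R)-2-(trimethylsilyl)cyclopropyl]non-1-en-7-yn-3-ol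
Conditions: (S)-2-methyl-CBS-oxazaborolidine (0.3 equiv), catecholborane (2 equiv), toluene, −78 °C
Reagents that add atoms: none
Why: Corey–Bakshi–Shibata reduction of an α-substituted enone, in which the branched alkenyl group acts as the large substituent so that the (S)-catalyst gives the (R)-allylic alcohol (future C7) by 1,2-reduction only.

Step 17
Reactants: 27 (3R,5S,6R)-5-[(2S,3S)-3-acetoxy-6-methylhept-6-en-2-yl]-6-(tert-butyldimethylsilyloxy)-2-[(1S,2R)-2-(trimethylsilyl)cyclopropyl]non-1-en-7-yn-3-ol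
Product: 28 (3R,5S,6R)-5-[(2S,3S)-3-acetoxy-6-methylhept-6-en-2-yl]-3,6-bis(tert-butyldimethylsilyloxy)-2-[(1S,2R)-2-(trimethylsilyl)cyclopropyl]non-1-en-7-yne
Conditions: TBSOTf, 2,6-lutidine, CH2Cl2, −78 to 0 °C
Reagents that add atoms: tert-butyldimethylsilyl triflate, CC(C)(C)[Si](C)(C)OS(=O)(=O)C(F)(F)F
Why: Silylation masks the allylic alcohol, which could otherwise be isomerised to a ketone by the rhodium catalyst of the next step.

Step 18
Reactants: 28 (3R,5S,6R)-5-[(2S,3S)-3-acetoxy-6-methylhept-6-en-2-yl]-3,6-bis(tert-butyldimethylsilyloxy)-2-[(1S,2R)-2-(trimethylsilyl)cyclopropyl]non-1-en-7-yne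
Product: 29 (2S,3S)-2-[(2R,4R,5S,7R,8aS)-4,7-bis(tert-butyldimethylsilyloxy)-3-methyl-8-methylidene-2-(trimethylsilyl)-1,2,4,5,6,7,8,8a-octahydroazulen-5-yl]-6-methylhept-6-en-3-yl acetate
Conditions: [Rh(CO)2Cl]2 (5 mol %), toluene (0.01 M), 100 °C, Ar
Reagents that add atoms: none
Why: Proposed new method: monovalent rhodium should bind the 1,1-disubstituted alkene and insert into the adjacent cyclopropane bond C8a–C2 to give a π-allyl/σ-alkyl trivalent rhodium species, the tethered alkyne then inserts into the Rh–allyl bond at C8a (C3a–C8a), and C(sp2)–C(sp3) reductive elimination from the six-membered rhodacycle forms C2–C3. The closest known reaction types are the rhodium-catalysed intramolecular (3+2) cycloaddition of vinylcyclopropanes whose 2π partner hangs on the internal vinyl carbon (known for alkenes, including bicyclo[5.3.0]decane products) and the (3+2) cycloaddition of alkyne-tethered vinylcyclopropanes, whereas an internal alkyne on this tether and a silyl-substituted cyclopropane are new. Ring B closes by a 7-exo-dig migratory insertion inside the metal template and ring A by the reductive elimination, while the (5+2) alternative is shut off because a tether on C8 would force a bridgehead alkene. Both new stereocentres are inherited from the cyclopropane, since C–C cleavage, insertion on the rhodium-bound allyl face and reductive elimination should all run with retention, so that C8a and C2 keep the trans relation and the absolute sense set in step 11. The step needs cleavage of the silyl-bearing bond C8a–C2 and not of C8a–C1, which is expected from α-silyl stabilisation of the Rh–C bond and from the bias of [Rh(CO)2Cl]2, seen in related (5+2) cycloadditions, for the cyclopropane bond that carries a carbanion-stabilising group. The remote isopropenyl group cannot reach the metal through a small ring and should stay a spectator.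

Step 19
Reactants: 29 (2S,3S)-2-[(2R,4R,5S,7R,8aS)-4,7-bis(tert-butyldimethylsilyloxy)-3-methyl-8-methylidene-2-(trimethylsilyl)-1,2,4,5,6,7,8,8a-octahydroazulen-5-yl]-6-methylhept-6-en-3-yl acetate
Product: 30 (2S,3S)-2-[(3aS,4R,5S,7R,8aR)-4,7-bis(tert-butyldimethylsilyloxy)-3-methyl-8-methylidene-1,3a,4,5,6,7,8,8a-octahydroazulen-5-yl]-6-methylhept-6-en-3-yl acetate
Conditions: CF3CO2H (3 equiv), CH2Cl2, −20 °C; aq. NaHCO3
Reagents that add atoms: none
Why: Anti SE2′ protodesilylation of an allylsilane, in which the most nucleophilic alkene is protonated at C3a on the face opposite the C2–Si bond and loss of silicon from the β-silyl cation places the alkene at C2=C3, which sets H-3a trans to H-8a.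

Step 20
Reactants: 30 (2S,3S)-2-[(3aS,4R,5S,7R,8aR)-4,7-bis(tert-butyldimethylsilyloxy)-3-methyl-8-methylidene-1,3a,4,5,6,7,8,8a-octahydroazulen-5-yl]-6-methylhept-6-en-3-yl acetate
Product: 31 (2S,3S)-2-[(3aS,4R,5S,7R,8aR)-4,7-dihydroxy-3-methyl-8-methylidene-1,3a,4,5,6,7,8,8a-octahydroazulen-5-yl]-6-methylhept-6-en-3-yl acetate
Conditions: HF·pyridine, pyridine, THF, 0 °C to rt
Reagents that add atoms: none
Why: Buffered fluoride cleavage of both TBS ethers is non-basic, so the acetate neither hydrolyses nor migrates and the three alkenes are not isomerised.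

Compound list
1 | ethyl 4-methylpent-4-enoate | CCOC(=O)CCC(C)=C | starting material
2 | 4-methylpent-4-enal | O=CCCC(C)=C | intermediate
3 | (3S,4S)-3,7-dimethylocta-1,7-dien-4-yl bis(isopinocampheyl)borinate (isopinocampheyl stereocentres left unspecified in the SMILES here and in step 2) | C=C(C)CC[C@H](OB(C1CC2CC(C1C)C2(C)C)C1CC2CC(C1C)C2(C)C)[C@@H](C)C=C | intermediate
4 | (3S,4S)-3,7-dimethylocta-1,7-dien-4-ol | C=C(C)CC[C@H](O)[C@@H](C)C=C | intermediate
5 | O-(disiamylboryl)-1-(disiamylboryl) adduct of 4 | C=C(C)CC[C@H](OB(C(C)C(C)C)C(C)C(C)C)[C@@H](C)CCB(C(C)C(C)C)C(C)C(C)C | intermediate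
6 | (3S,4S)-3,7-dimethyloct-7-ene-1,4-diol | C=C(C)CC[C@H](O)[C@@H](C)CCO | intermediate
7 | (4S,5S)-4-methyl-5-(3-methylbut-3-enyl)oxolan-2-ol (lactol, anomers) | C=C(C)CC[C@@H]1OC(O)C[C@@H]1C | intermediate
8 | (4S,5S)-4-methyl-5-(3-methylbut-3-enyl)oxolan-2-one | C=C(C)CC[C@@H]1OC(=O)C[C@@H]1C | intermediate
9 | lithium enolate of 8 | C=C(C)CC[C@@H]1OC(O[Li])=C[C@@H]1C | intermediate
10 | tert-butyl 2-[(3S,4S,5S)-4-methyl-5-(3-methylbut-3-enyl)-2-oxooxolan-3-yl]acetate | C=C(C)CC[C@@H]1OC(=O)[C@@H](CC(=O)OC(C)(C)C)[C@@H]1C | intermediate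
11 | tert-butyl (3S)-3-[(2S,3S)-3-hydroxy-6-methylhept-6-en-2-yl]-4-oxohept-5-ynoate | C=C(C)CC[C@H](O)[C@@H](C)[C@@H](C(=O)C#CC)CC(=O)OC(C)(C)C | intermediate
12 | tert-butyl (3S)-3-[(2S,3S)-3-acetoxy-6-methylhept-6-en-2-yl]-4-oxohept-5-ynoate | C=C(C)CC[C@H](OC(C)=O)[C@@H](C)[C@@H](C(=O)C#CC)CC(=O)OC(C)(C)C | intermediate
13 | tert-butyl (3S,4R)-3-[(2S,3S)-3-acetoxy-6-methylhept-6-en-2-yl]-4-hydroxyhept-5-ynoate | C=C(C)CC[C@H](OC(C)=O)[C@@H](C)[C@@H]([C@@H](O)C#CC)CC(=O)OC(C)(C)C | intermediate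
14 | tert-butyl (3S,4R)-3-[(2S,3S)-3-acetoxy-6-methylhept-6-en-2-yl]-4-(tert-butyldimethylsilyloxy)hept-5-ynoate | C=C(C)CC[C@H](OC(C)=O)[C@@H](C)[C@@H]([C@@H](O[Si](C)(C)C(C)(C)C)C#CC)CC(=O)OC(C)(C)C | intermediate
15 | trimethylsilyl ester of 16 | C=C(C)CC[C@H](OC(C)=O)[C@@H](C)[C@@H]([C@@H](O[Si](C)(C)C(C)(C)C)C#CC)CC(=O)O[Si](C)(C)C | intermediate
16 | (3S,4R)-3-[(2S,3S)-3-acetoxy-6-methylhept-6-en-2-yl]-4-(tert-butyldimethylsilyloxy)hept-5-ynoic acid | C=C(C)CC[C@H](OC(C)=O)[C@@H](C)[C@@H]([C@@H](O[Si](C)(C)C(C)(C)C)C#CC)CC(=O)O | intermediate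
17 | (E)-3-(trimethylsilyl)prop-2-en-1-ol | C[Si](C)(C)/C=C/CO | starting material
18 | [(1S,2R)-2-(trimethylsilyl)cyclopropyl]methanol | OC[C@@H]1C[C@H]1[Si](C)(C)C | intermediate
19 | (1S,2R)-2-(trimethylsilyl)cyclopropane-1-carbaldehyde | O=C[C@@H]1C[C@H]1[Si](C)(C)C | intermediate
20 | [(1R,2S)-2-ethynylcyclopropyl]trimethylsilane | C#C[C@@H]1C[C@H]1[Si](C)(C)C | intermediate
21 | diisobutyl{1-[(1S,2R)-2-(trimethylsilyl)cyclopropyl]vinyl}alane | C=C([Al](CC(C)C)CC(C)C)[C@@H]1C[C@H]1[Si](C)(C)C | intermediate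
22 | [(1R,2R)-2-(1-bromovinyl)cyclopropyl]trimethylsilane | C=C(Br)[C@@H]1C[C@H]1[Si](C)(C)C | intermediate
23 | acid chloride of 16 | C=C(C)CC[C@H](OC(C)=O)[C@@H](C)[C@@H]([C@@H](O[Si](C)(C)C(C)(C)C)C#CC)CC(=O)Cl | intermediate
24 | vinyllithium from 22 (cyclopropane configuration retained) | [Li]C(=C)[C@@H]1C[C@H]1[Si](C)(C)C | intermediate
25 | vinylzinc chloride from 24 (cyclopropane configuration retained) | Cl[Zn]C(=C)[C@@H]1C[C@H]1[Si](C)(C)C | intermediate
26 | (5S,6R)-5-[(2S,3S)-3-acetoxy-6-methylhept-6-en-2-yl]-6-(tert-butyldimethylsilyloxy)-2-[(1S,2R)-2-(trimethylsilyl)cyclopropyl]non-1-en-7-yn-3-one | C=C(C)CC[C@H](OC(C)=O)[C@@H](C)[C@@H]([C@@H](O[Si](C)(C)C(C)(C)C)C#CC)CC(=O)C(=C)[C@@H]1C[C@H]1[Si](C)(C)C | intermediate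
27 | (3R,5S,6R)-5-[(2S,3S)-3-acetoxy-6-methylhept-6-en-2-yl]-6-(tert-butyldimethylsilyloxy)-2-[(1S,2R)-2-(trimethylsilyl)cyclopropyl]non-1-en-7-yn-3-ol | C=C(C)CC[C@H](OC(C)=O)[C@@H](C)[C@@H]([C@@H](O[Si](C)(C)C(C)(C)C)C#CC)C[C@@H](O)C(=C)[C@@H]1C[C@H]1[Si](C)(C)C | intermediate
28 | (3R,5S,6R)-5-[(2S,3S)-3-acetoxy-6-methylhept-6-en-2-yl]-3,6-bis(tert-butyldimethylsilyloxy)-2-[(1S,2R)-2-(trimethylsilyl)cyclopropyl]non-1-en-7-yne | C=C(C)CC[C@H](OC(C)=O)[C@@H](C)[C@@H]([C@@H](O[Si](C)(C)C(C)(C)C)C#CC)C[C@@H](O[Si](C)(C)C(C)(C)C)C(=C)[C@@H]1C[C@H]1[Si](C)(C)C | intermediate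
29 | (2S,3S)-2-[(2R,4R,5S,7R,8aS)-4,7-bis(tert-butyldimethylsilyloxy)-3-methyl-8-methylidene-2-(trimethylsilyl)-1,2,4,5,6,7,8,8a-octahydroazulen-5-yl]-6-methylhept-6-en-3-yl acetate | C=C(C)CC[C@H](OC(C)=O)[C@@H](C)[C@@H]1C[C@@H](O[Si](C)(C)C(C)(C)C)C(=C)[C@@H]2C[C@@H]([Si](C)(C)C)C(C)=C2[C@@H]1O[Si](C)(C)C(C)(C)C | intermediate
30 | (2S,3S)-2-[(3aS,4R,5S,7R,8aR)-4,7-bis(tert-butyldimethylsilyloxy)-3-methyl-8-methylidene-1,3a,4,5,6,7,8,8a-octahydroazulen-5-yl]-6-methylhept-6-en-3-yl acetate | C=C(C)CC[C@H](OC(C)=O)[C@@H](C)[C@@H]1C[C@@H](O[Si](C)(C)C(C)(C)C)C(=C)[C@@H]2CC=C(C)[C@H]2[C@@H]1O[Si](C)(C)C(C)(C)C | intermediate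
31 | (2S,3S)-2-[(3aS,4R,5S,7R,8aR)-4,7-dihydroxy-3-methyl-8-methylidene-1,3a,4,5,6,7,8,8a-octahydroazulen-5-yl]-6-methylhept-6-en-3-yl acetate | C=C(C)CC[C@H](OC(C)=O)[C@@H](C)[C@@H]1C[C@@H](O)C(=C)[C@@H]2CC=C(C)[C@H]2[C@@H]1O | target

Total step count: 20. Longest linear sequence: 16 steps (steps 1–10 and 15–20).

Steps most likely to fail

1. Step 18. Rhodium may insert into the unsubstituted cyclopropane bond, the metallacycle may collapse by β-hydride elimination to dienes, or the seven-membered closure may simply not occur.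
   - The fallback sets out from acid chloride 23 (made from 16 as in step 15) and comes back at 30. It uses only known reaction types.
   - 23 is reduced with LiAlH(Ot-Bu)3 (THF, −78 °C) to the aldehyde F1.
   - Indium-mediated coupling with 4-bromobut-2-ynyl acetate (indium powder, THF/H2O) gives, by SE2′ attack, the α-allenic alcohol F2. The C7 carbinol epimers have to be separated at this point.
   - Silylation (TBSOTf, 2,6-lutidine) gives the allenyne F3.
   - An allenic Pauson–Khand reaction ([Rh(CO)2Cl]2, CO 1 atm, toluene, 90 °C) engages the distal allene bond and is an established entry to bicyclo[5.3.0]decadienones. It should give the cross-conjugated dienone F4.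
   - Tsuji hydrogenolysis of the allylic acetate (Pd2(dba)3·CHCl3, PBu3, HCO2H, Et3N, THF) delivers hydride to the more substituted allyl terminus C8a and gives the exo-methylene enone F5.
   - Condensation with TsNHNH2 gives the tosylhydrazone F6.
   - Catecholborane and then NaOAc·3H2O (reductive 1,3-transposition through an allylic diazene) put hydride on C2 from the face away from C8. The retro-ene step therefore hands hydrogen to C3a on the hindered face and gives the trans-fused 30.

2. Step 6. A second acetylide addition, enolisation with epimerisation next to the new ketone, or closure to a hemiketal that resists acetylation may erode the step.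
   - The fallback sets out from 10 and comes back at 11.
   - The lactone is opened first with MeNH(OMe)·HCl and i-PrMgCl (THF, −20 °C) to the hydroxy Weinreb amide F7.
   - The free hydroxyl is masked (TESCl, imidazole) as the silyl ether F8.
   - 1-Propynylmagnesium bromide (THF, 0 °C) adds once, through the stable chelate, to give the ynone F9.
   - Mild acid (AcOH/THF/H2O) removes the triethylsilyl group to give 11.

3. Step 3. The 1,1-disubstituted alkene may be hydroborated in competition with the vinyl group.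
   - The fallback sets out from 4 and comes back at lactol 7.
   - It replaces boron chemistry by an aldehyde-selective, nitrite-modified Wacker oxidation (PdCl2(PhCN)2, CuCl2·2H2O, AgNO2, t-BuOH/MeNO2, O2).
   - 1,1-Disubstituted alkenes are inert to this oxidation. The aldehyde formed from the vinyl group closes onto the neighbouring hydroxyl to give 7, which is oxidised as in step 4.

Further compounds
F1 | step 18 | (3S,4R)-3-[(2S,3S)-3-acetoxy-6-methylhept-6-en-2-yl]-4-(tert-butyldimethylsilyloxy)hept-5-ynal | C=C(C)CC[C@H](OC(C)=O)[C@@H](C)[C@@H]([C@@H](O[Si](C)(C)C(C)(C)C)C#CC)CC=O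
F2 | step 18 | (4R,6S,7R)-6-[(2S,3S)-3-acetoxy-6-methylhept-6-en-2-yl]-3-(acetoxymethyl)-7-(tert-butyldimethylsilyloxy)deca-1,2-dien-8-yn-4-ol | C=C(C)CC[C@H](OC(C)=O)[C@@H](C)[C@@H]([C@@H](O[Si](C)(C)C(C)(C)C)C#CC)C[C@@H](O)C(COC(C)=O)=C=C
F3 | step 18 | 4-O-TBS ether of F2 | C=C(C)CC[C@H](OC(C)=O)[C@@H](C)[C@@H]([C@@H](O[Si](C)(C)C(C)(C)C)C#CC)C[C@@H](O[Si](C)(C)C(C)(C)C)C(COC(C)=O)=C=C
F4 | step 18 | (2S,3S)-2-[(4R,5S,7R)-8-(acetoxymethyl)-4,7-bis(tert-butyldimethylsilyloxy)-3-methyl-2-oxo-1,2,4,5,6,7-hexahydroazulen-5-yl]-6-methylhept-6-en-3-yl acetate | C=C(C)CC[C@H](OC(C)=O)[C@@H](C)[C@@H]1C[C@@H](O[Si](C)(C)C(C)(C)C)C(COC(C)=O)=C2CC(=O)C(C)=C2[C@@H]1O[Si](C)(C)C(C)(C)C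
F5 | step 18 | (2S,3S)-2-[(4R,5S,7R,8aS)-4,7-bis(tert-butyldimethylsilyloxy)-3-methyl-8-methylidene-2-oxo-1,2,4,5,6,7,8,8a-octahydroazulen-5-yl]-6-methylhept-6-en-3-yl acetate | C=C(C)CC[C@H](OC(C)=O)[C@@H](C)[C@@H]1C[C@@H](O[Si](C)(C)C(C)(C)C)C(=C)[C@@H]2CC(=O)C(C)=C2[C@@H]1O[Si](C)(C)C(C)(C)C
F6 | step 18 | 4-methylbenzenesulfonylhydrazone of F5 | C=C(C)CC[C@H](OC(C)=O)[C@@H](C)[C@@H]1C[C@@H](O[Si](C)(C)C(C)(C)C)C(=C)[C@@H]2CC(=NNS(=O)(=O)c3ccc(C)cc3)C(C)=C2[C@@H]1O[Si](C)(C)C(C)(C)C
F7 | step 6 | tert-butyl (3S)-3-[(2S,3S)-3-hydroxy-6-methylhept-6-en-2-yl]-4-[methoxy(methyl)amino]-4-oxobutanoate | C=C(C)CC[C@H](O)[C@@H](C)[C@@H](C(=O)N(C)OC)CC(=O)OC(C)(C)C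
F8 | step 6 | O-triethylsilyl ether of F7 | C=C(C)CC[C@H](O[Si](CC)(CC)CC)[C@@H](C)[C@@H](C(=O)N(C)OC)CC(=O)OC(C)(C)C
F9 | step 6 | O-triethylsilyl ether of 11 | C=C(C)CC[C@H](O[Si](CC)(CC)CC)[C@@H](C)[C@@H](C(=O)C#CC)CC(=O)OC(C)(C)C
F0 | step 3 | none | none
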